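**Retrosynthetic overview**
1. The E-enone is made last, by an aprotic lithium-polyanion aldol condensation of acetophenone 11 with aldehyde 12, then buffered fluoride. No acid is used once the allylic alcohol exists.
2. Key step: (Z)-Ar–CH=CH–CMe2OH ⇒ coumarin + 2 MeLi. The Z geometry is stored in a sacrificial lactone ring while the acetyl group is hidden as its silyl enol ether/enolate. This replaces the usual Sonogashira/Lindlar or prenyl-oxidation tactics.
3. Acetylcoumarin 7 ⇒ regioconvergent C-acetylation of 5-hydroxy-7-methoxycoumarin. Attack at C6 or C8 maps onto the same target carbon once the lactone is opened.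
4. Coumarin ⇒ phloroglucinol + ethyl propiolate.
5. Ring order: ring A is bought. A temporary pyranone ring is formed in step 1 and destroyed in step 5. Ring B arrives intact in step 6.

Assumption: the target has no stereocentre and is achiral, so "single enantiomer" is read as the single geometric isomer (side chain Z, enone E).

**Step 1**
Reactants: 1 phloroglucinol (benzene-1,3,5-triol); 2 ethyl propiolate
Product: 3, 5,7-dihydroxycoumarin (5,7-dihydroxy-2H-chromen-2-one)
Conditions: ZnCl2 (1 equiv), dioxane, 100 °C, 2 h
Reagents that add atoms: ethyl propiolate, C#CC(=O)OCC (EtOH is lost)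
Why: Pechmann-type conjugate hydroarylation of the propiolate by the C3-symmetric, highly nucleophilic phenol, followed by lactonisation, can give only one regioisomer, and closing the six-membered lactone forces the new C3=C4 alkene to be cis, which is the geometry the target needs.

**Step 2**
Reactants: 3; 4 iodomethane
Product: 5, 5-hydroxy-7-methoxycoumarin
Conditions: MeI (1.05 equiv), K2CO3 (1.0 equiv), acetone, rt → 40 °C; chromatography
Reagents that add atoms: iodomethane, CI
Why: In this base-limited Williamson etherification the 7-OH is the most acidic site (para-quinoid vinylogous acid through C4a–C4=C3–C2=O) and is unhindered, whereas the 5-OH is peri to H-4, so the 7-phenoxide forms and is methylated preferentially, and the dimethyl ether and minor 5-OMe isomer are removed by chromatography.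

**Step 3**
Reactants: 5; 6 acetic anhydride
Product: 7, 6-acetyl-5-hydroxy-7-methoxycoumarin
Conditions: Ac2O (2.5 equiv), BF3·OEt2 (4 equiv), 90 °C, 3 h; then NaOAc, aq. MeOH, 60 °C (cleaves the BF2 chelate)
Reagents that add atoms: acetic anhydride, CC(=O)OC(C)=O
Why: One-pot O-acetylation/Fries rearrangement (Friedel–Crafts acylation) on a phloroglucinol-type ring is driven to C6 by the O–BF2–O chelate with the 5-OH, BF3 rather than AlCl3 spares the 7-OMe, and attack at the only other open position (C8) would give an isomer that converges on the same compound 11 in step 5.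

**Step 4**
Reactants: 7; 8 trimethylsilyl triflate
Product: 9, 7-methoxy-5-(trimethylsilyloxy)-6-[1-(trimethylsilyloxy)ethenyl]-2H-chromen-2-one
Conditions: TMSOTf (2.6 equiv), Et3N (4 equiv), CH2Cl2, 0 °C → rt, 1 h; Et2O/pentane, cold aq. NaHCO3 wash; used crude
Reagents that add atoms: TMSOTf, C[Si](C)(C)OS(=O)(=O)C(F)(F)F
Why: Soft enolisation/silylation turns the ketone into a silyl enol ether and caps the phenol so the lactone is not deactivated as a phenoxide, and the lactone has no α-hydrogens and is untouched.

**Step 5 (key step)**
Reactants: 9; 10 methyllithium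
Product: 11, 1-{2,4-dihydroxy-3-[(1Z)-3-hydroxy-3-methylbut-1-en-1-yl]-6-methoxyphenyl}ethan-1-one
Conditions: 9 added to MeLi (6 equiv), THF/Et2O, −78 °C, 1 h → 0 °C, 1 h; inverse quench into pH 7 phosphate buffer, 0 °C; Et3N-deactivated SiO2, subdued light
Reagents that add atoms: methyllithium, [Li]C (two CH3 groups retained)
Why: In this double 1,2-addition of an organolithium to a lactone (the classical coumarin → cis-diol opening), hard MeLi attacks C2 (C4 is shielded by the peri 5-OSiMe3), the hemiketal alkoxide collapses to the (Z)-enone phenoxide and this takes up the second MeLi, so the Z alkene is inherited from the ring, while the ketone survives first as silyl enol ether and then, after Si–O cleavage by MeLi (Me4Si by-product), as its lithium enolate, and it is released together with the phenols on neutral quench.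

**Step 6**
Reactants: 11; 12 4-(tert-butyldimethylsilyloxy)benzaldehyde
Product: 13, (2E)-3-[4-(tert-butyldimethylsilyloxy)phenyl]-1-{2,4-dihydroxy-3-[(1Z)-3-hydroxy-3-methylbut-1-en-1-yl]-6-methoxyphenyl}prop-2-en-1-one
Conditions: LiHMDS (5.2 equiv), THF, −78 → −20 °C, 1 h; 12 (1.5 equiv), −78 °C → rt, 14 h; poured into cold pH 7 buffer; subdued light (partly desilylated material is carried on together)
Reagents that add atoms: 4-(TBSO)benzaldehyde, O=Cc1ccc(O[Si](C)(C)C(C)(C)C)cc1 (H2O is lost)
Why: This aldol condensation on the lithium tetra-anion (two phenoxides, alkoxide, enolate) in aprotic medium is a known way to make polyhydroxychalcones without OH protection, E1cB elimination on warming gives the conjugated E-enone under thermodynamic control (any ArCH=NSiMe3 formed from excess LiHMDS funnels to the same enone by Mannich/E1cB), the Z-styrene and tertiary alkoxide are inert to base, and the cold neutral quench avoids both acid-induced chromene formation and base-induced flavanone closure.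

**Step 7**
Reactants: 13
Product: 14, (2E)-1-{2,4-dihydroxy-3-[(1Z)-3-hydroxy-3-methylbut-1-en-1-yl]-6-methoxyphenyl}-3-(4-hydroxyphenyl)prop-2-en-1-one
Conditions: TBAF/AcOH (1:1, 1.2 equiv), THF, 0 °C, 15 min; pH 7 work-up; Sephadex LH-20 (MeOH) or C18
Reagents that add atoms: none
Why: Fluoride desilylation of an aryl silyl ether activated by the para-enone is fast at 0 °C, and the AcOH buffer keeps the medium near neutral, so oxa-Michael closure to the flavanone, ionisation of the tertiary allylic alcohol to the 2,2-dimethylchromene, and alkene isomerisation are all avoided.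

**Compound list**

| No. | Name | SMILES | Role |
|---|---|---|---|
| 1 | phloroglucinol | Oc1cc(O)cc(O)c1 | starting material |
| 2 | ethyl propiolate | C#CC(=O)OCC | starting material |
| 3 | 5,7-dihydroxycoumarin | O=c1ccc2c(O)cc(O)cc2o1 | intermediate |
| 4 | iodomethane | CI | starting material (reagent) |
| 5 | 5-hydroxy-7-methoxycoumarin | O=c1ccc2c(O)cc(OC)cc2o1 | intermediate |
| 6 | acetic anhydride | CC(=O)OC(C)=O | starting material (reagent) |
| 7 | 6-acetyl-5-hydroxy-7-methoxycoumarin | O=c1ccc2c(O)c(C(C)=O)c(OC)cc2o1 | intermediate |
| 8 | trimethylsilyl triflate | C[Si](C)(C)OS(=O)(=O)C(F)(F)F | starting material (reagent) |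
| 9 | 7-methoxy-5-(TMSO)-6-[1-(TMSO)ethenyl]coumarin | O=c1ccc2c(O[Si](C)(C)C)c(C(=C)O[Si](C)(C)C)c(OC)cc2o1 | intermediate |
| 10 | methyllithium | [Li]C | starting material (reagent) |
| 11 | (Z)-3-(3-hydroxy-3-methylbut-1-enyl)-2,4-dihydroxy-6-methoxyacetophenone | CC(=O)c1c(OC)cc(O)c(/C=C\C(C)(C)O)c1O | intermediate |
| 12 | 4-(tert-butyldimethylsilyloxy)benzaldehyde | O=Cc1ccc(O[Si](C)(C)C(C)(C)C)cc1 | starting material |
| 13 | 4-O-TBS derivative of the target | COc1cc(O)c(/C=C\C(C)(C)O)c(O)c1C(=O)/C=C/c1ccc(O[Si](C)(C)C(C)(C)C)cc1 | intermediate |
| 14 | (2E)-1-{2,4-dihydroxy-3-[(1Z)-3-hydroxy-3-methylbut-1-en-1-yl]-6-methoxyphenyl}-3-(4-hydroxyphenyl)prop-2-en-1-one | COc1cc(O)c(/C=C\C(C)(C)O)c(O)c1C(=O)/C=C/c1ccc(O)cc1 | target |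

**Total steps:** 7. **Longest linear sequence:** 7 (steps 4 and 5 are telescoped without purifying 9).

**Steps most likely to fail**
1. **Step 5.** Possible failures are 1,4-addition, stalling at the methyl ketone, premature enolate chemistry, and cyclodehydration to the chromene on work-up. Fallback: abandon the lactone opening and make the Z-alkene by stereoretentive Suzuki–Miyaura coupling. The partners would be 3-iodo-2,4-bis(silyloxy)-6-methoxyacetophenone and 5,5-dimethyl-1,2-oxaborol-2(5H)-ol, the cyclic Z-alkenylboronic half-ester from trans-hydroboration of 2-methylbut-3-yn-2-ol. The geometry is again ring-locked, and there is no organolithium/ketone conflict.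
2. **Step 6.** The tetra-anion may be insoluble, the reaction may stop at the aldol, or flavanone may form. Fallback: replace the aldol with a Horner–Wadsworth–Emmons olefination. Chloroacetylate 5 instead of acetylating it, then carry out Finkelstein/Arbuzov chemistry to the 6-(diethylphosphonoacetyl)coumarin. The lithium anion of this β-ketophosphonate is itself inert to MeLi, so it replaces the silyl enol ether mask. After lactone opening it olefinates 12 directly to the E-enone, with no dehydration step.
3. **Step 2.** The 7-OH versus 5-OH selectivity may be insufficient, or over-methylation may dominate. Fallback: build 5 from a symmetric precursor. Take 2,4,6-trihydroxybenzaldehyde through chelation-controlled 4-O-methylation to 2,6-dihydroxy-4-methoxybenzaldehyde. Then run a Wittig/lactonisation with Ph3P=CHCO2Et in refluxing PhNEt2. The two ortho OH groups are equivalent, so only 5 can form.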